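The synthesis cuts the C2–C3 bond of the oxolane ring. C2 is a CH flanked by the ring oxygen O1 and the dimethoxyphenyl ring, so in an open-chain precursor it is the activated OCH2 of a veratryl ether, while C3 becomes the carbenoid carbon of an α-diazo-β-keto ester. A chiral dirhodium carboxylate inserts the carbenoid into one of the two enantiotopic benzylic C–H bonds, closing the ring and fixing C2 in one operation. The C2 aryl group then directs a cis-hydrogenation of the derived enol acetate, which sets C3 and C4 all-cis. Reduction and selective acylation of the primary alcohol complete the synthesis.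

Key step: step 3

Assumption: One enantiomer of Rh2(PTTL)4 (dirhodium tetrakis[N-phthaloyl-tert-leucinate]) is taken to favour insertion into the benzylic hydrogen that leads to (2S)-5; that enantiomer is meant in step 3.

Step 1
Reactants: 1 3,4-dimethoxybenzyl alcohol; 2 methyl 4-chloro-3-oxobutanoate
Product: 3 methyl 4-[(3,4-dimethoxybenzyl)oxy]-3-oxobutanoate
Conditions: NaH (2.2 equiv), THF, 0 °C to rt; then aq HCl
Reagents that add atoms: none
Why: Williamson ether synthesis, in which the sodium alkoxide of 1 displaces the primary chloride of 2 while the second equivalent of base holds the β-keto ester as its enolate and so protects it from transesterification; no stereocentre is formed.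

Step 2
Reactants: 3 methyl 4-[(3,4-dimethoxybenzyl)oxy]-3-oxobutanoate
Product: 4 methyl 2-diazo-4-[(3,4-dimethoxybenzyl)oxy]-3-oxobutanoate
Conditions: 4-acetamidobenzenesulfonyl azide, Et3N, MeCN, 0 °C to rt
Reagents that add atoms: 4-acetamidobenzenesulfonyl azide, CC(=O)Nc1ccc(cc1)S(=O)(=O)N=[N+]=[N-]
Why: Regitz diazo transfer to the doubly activated methylene of the β-keto ester, which is acidic enough for Et3N; no stereocentre is formed.

Step 3
Reactants: 4 methyl 2-diazo-4-[(3,4-dimethoxybenzyl)oxy]-3-oxobutanoate
Product: 5 methyl (2S)-2-(3,4-dimethoxyphenyl)-4-oxooxolane-3-carboxylate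
Conditions: Rh2(PTTL)4 (1 mol %; ligand enantiomer chosen for the drawn configuration of 5), CH2Cl2, 0 °C to rt
Reagents that add atoms: none
Why: Loss of N2 from 4 at the divalent-rhodium dimer gives an electrophilic rhodium-bound carbene at the future C3, which inserts in a concerted, asynchronous three-centre fashion into a benzylic C–H bond of the OCH2Ar group, the most hydridic C–H in the molecule because of the ether oxygen lone pair and the electron-rich aryl ring. The closest known reaction type is the dirhodium carboxylate-catalysed intramolecular 1,5-C–H insertion of α-diazo-β-keto esters next to ether oxygen (oxolan-3-one synthesis) and its enantioselective versions with N-phthaloyl amino acid ligands. The oxolane ring is closed by 1,5-insertion through a five-membered transition state, from the carbenoid carbon to the fifth atom of the chain. The new stereocentre C2 is set by the chiral ligand sphere, which differentiates the two enantiotopic benzylic hydrogens; C3 is formed as an enolisable centre and is defined only in step 5. The step needs site selectivity, secured by the five-membered transition state and oxygen activation, which favour this C–H over aromatic addition or a four-membered oxonium ylide, and enantioselectivity, which rests on catalyst control because the substrate is achiral.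

Step 4
Reactants: 5 methyl (2S)-2-(3,4-dimethoxyphenyl)-4-oxooxolane-3-carboxylate
Product: 6 methyl (2R)-4-acetoxy-2-(3,4-dimethoxyphenyl)-2,5-dihydrofuran-3-carboxylate
Conditions: Ac2O, Et3N, DMAP (cat.), CH2Cl2, 0 °C
Reagents that add atoms: acetic anhydride, CC(=O)OC(C)=O
Why: O-Acylation of the β-keto ester enolate (nucleophilic acyl substitution) should give the ester-conjugated enol acetate, which locks the C3=C4 double bond for hydrogenation while C2, not being α to a carbonyl, keeps its configuration (the descriptor changes only because the priorities change).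

Step 5
Reactants: 6 methyl (2R)-4-acetoxy-2-(3,4-dimethoxyphenyl)-2,5-dihydrofuran-3-carboxylate
Product: 7 methyl (2S,3S,4S)-4-acetoxy-2-(3,4-dimethoxyphenyl)oxolane-3-carboxylate
Conditions: H2 (4 atm), 5 % Rh/Al2O3, EtOAc, rt
Reagents that add atoms: none
Why: Heterogeneous catalytic syn-hydrogenation of the tetrasubstituted enol acetate should deliver both hydrogens to the face of the C3=C4 bond opposite the C2 aryl group, so that the C3 ester and the C4 acetoxy group end up cis to the aryl group (C3 and C4 set by substrate control from C2), and rhodium on alumina is chosen because it rarely cleaves allylic or benzylic C–O bonds.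

Step 6
Reactants: 7 methyl (2S,3S,4S)-4-acetoxy-2-(3,4-dimethoxyphenyl)oxolane-3-carboxylate
Product: 8 (3S,4R,5S)-5-(3,4-dimethoxyphenyl)-4-(hydroxymethyl)oxolan-3-ol
Conditions: LiAlH4 (2.5 equiv), THF, −20 °C to 0 °C; then H2O, aq NaOH
Reagents that add atoms: none
Why: Hydride reduction of the methyl ester to the primary alcohol with simultaneous reductive cleavage of the acetate (LiAlH4 ester reduction), run cold so that the β-acetoxy ester is reduced before it can epimerise at C3 or eliminate; no stereocentre is changed.

Step 7
Reactants: 8 (3S,4R,5S)-5-(3,4-dimethoxyphenyl)-4-(hydroxymethyl)oxolan-3-ol; 9 3,4-dimethoxybenzoyl chloride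
Product: 10 [(2S,3R,4S)-2-(3,4-dimethoxyphenyl)-4-hydroxyoxolan-3-yl]methyl 3,4-dimethoxybenzoate
Conditions: 9 (1.05 equiv), 2,4,6-collidine, CH2Cl2, −40 °C to 0 °C
Reagents that add atoms: none
Why: Acylation with an acid chloride and a hindered pyridine base (nucleophilic acyl substitution) should select the unhindered primary alcohol over the secondary ring hydroxyl, which is flanked by two cis substituents; no stereocentre is touched.

Compound list
1 | 3,4-dimethoxybenzyl alcohol (veratryl alcohol) | COc1ccc(CO)cc1OC | starting material
2 | methyl 4-chloro-3-oxobutanoate (methyl 4-chloroacetoacetate) | COC(=O)CC(=O)CCl | starting material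
3 | methyl 4-[(3,4-dimethoxybenzyl)oxy]-3-oxobutanoate | COC(=O)CC(=O)COCc1ccc(OC)c(OC)c1 | intermediate
4 | methyl 2-diazo-4-[(3,4-dimethoxybenzyl)oxy]-3-oxobutanoate | COC(=O)C(=[N+]=[N-])C(=O)COCc1ccc(OC)c(OC)c1 | intermediate
5 | methyl (2S)-2-(3,4-dimethoxyphenyl)-4-oxooxolane-3-carboxylate (keto form shown; C3 is enolisable and left undefined) | COC(=O)C1C(=O)CO[C@@H]1c1ccc(OC)c(OC)c1 | intermediate
6 | methyl (2R)-4-acetoxy-2-(3,4-dimethoxyphenyl)-2,5-dihydrofuran-3-carboxylate | COC(=O)C1=C(OC(C)=O)CO[C@@H]1c1ccc(OC)c(OC)c1 | intermediate
7 | methyl (2S,3S,4S)-4-acetoxy-2-(3,4-dimethoxyphenyl)oxolane-3-carboxylate (all-cis) | COC(=O)[C@@H]1[C@H](OC(C)=O)CO[C@@H]1c1ccc(OC)c(OC)c1 | intermediate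
8 | (3S,4R,5S)-5-(3,4-dimethoxyphenyl)-4-(hydroxymethyl)oxolan-3-ol (all-cis diol) | OC[C@@H]1[C@H](O)CO[C@@H]1c1ccc(OC)c(OC)c1 | intermediate
9 | 3,4-dimethoxybenzoyl chloride | COc1ccc(cc1OC)C(Cl)=O | starting material
10 | [(2S,3R,4S)-2-(3,4-dimethoxyphenyl)-4-hydroxyoxolan-3-yl]methyl 3,4-dimethoxybenzoate | COc1ccc(C(=O)OC[C@@H]2[C@H](O)CO[C@@H]2c2ccc(OC)c(OC)c2)cc1OC | target

Total step count: 7. Longest linear sequence: 7 steps (1 to 10).

Steps most likely to fail

Step 3. The catalyst may discriminate poorly between the two enantiotopic benzylic hydrogens. The electron-rich aryl ring could also favour a stepwise hydride-transfer pathway that erodes the enantiomeric purity, or divert the carbenoid to aromatic addition. The fallback replaces asymmetric catalysis by resolution. Setting out from 4, decomposition with achiral Rh2(OAc)4 in CH2Cl2 should give racemic methyl 2-(3,4-dimethoxyphenyl)-4-oxooxolane-3-carboxylate F1. Condensation with (S)-1-phenylethylamine (AcOH cat., toluene, molecular sieves) should give two diastereomeric enamino esters. Methyl (2R)-2-(3,4-dimethoxyphenyl)-4-{[(1S)-1-phenylethyl]amino}-2,5-dihydrofuran-3-carboxylate F2 is separated by crystallisation or chromatography from its epimer, methyl (2S)-2-(3,4-dimethoxyphenyl)-4-{[(1S)-1-phenylethyl]amino}-2,5-dihydrofuran-3-carboxylate F3, which is discarded. Hydrolysis of F2 with dilute aqueous HCl in THF comes back to the route at 5.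

Step 5. The allylic and benzylic C2–O1 bond may undergo hydrogenolysis, the double bond may migrate toward C2 (loss of the C2 configuration or aromatisation to a furan), an aryl ring may be saturated, or face selectivity on the metal surface may be incomplete. The fallback reduces the ester before the alkene, so that a soluble, hydroxyl-binding iridium catalyst can be used. Setting out from 5, TBSOTf and Et3N in CH2Cl2 at −78 °C should give the silyl enol ether methyl (2R)-4-[(tert-butyldimethylsilyl)oxy]-2-(3,4-dimethoxyphenyl)-2,5-dihydrofuran-3-carboxylate F4. i-Bu2AlH in CH2Cl2 at −78 °C should reduce the conjugated ester to the allylic alcohol [(2R)-4-[(tert-butyldimethylsilyl)oxy]-2-(3,4-dimethoxyphenyl)-2,5-dihydrofuran-3-yl]methanol F5. Hydrogenation with [Ir(cod)(PCy3)(py)]PF6 in CH2Cl2 should add hydrogen anti to the C2 aryl group and give the all-cis alcohol [(2S,3S,4S)-4-[(tert-butyldimethylsilyl)oxy]-2-(3,4-dimethoxyphenyl)oxolan-3-yl]methanol F6. Bu4NF in THF removes the silyl group and comes back to the route at 8.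

Step 7. Regioselectivity may be lost through acylation of the ring hydroxyl, double acylation or acyl migration. The fallback is a Mitsunobu esterification, which activates the primary alcohol instead of the acid. Setting out from 8, 3,4-dimethoxybenzoic acid, PPh3 and diisopropyl azodicarboxylate in THF at 0 °C should give 10 directly; no new compound is formed (F0).

Further compounds
F1 | step 3 | methyl 2-(3,4-dimethoxyphenyl)-4-oxooxolane-3-carboxylate (racemic) | COC(=O)C1C(=O)COC1c1ccc(OC)c(OC)c1
F2 | step 3 | methyl (2R)-2-(3,4-dimethoxyphenyl)-4-{[(1S)-1-phenylethyl]amino}-2,5-dihydrofuran-3-carboxylate | COC(=O)C1=C(N[C@@H](C)c2ccccc2)CO[C@@H]1c1ccc(OC)c(OC)c1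
F3 | step 3 | methyl (2S)-2-(3,4-dimethoxyphenyl)-4-{[(1S)-1-phenylethyl]amino}-2,5-dihydrofuran-3-carboxylate | COC(=O)C1=C(N[C@@H](C)c2ccccc2)CO[C@H]1c1ccc(OC)c(OC)c1
F4 | step 5 | methyl (2R)-4-[(tert-butyldimethylsilyl)oxy]-2-(3,4-dimethoxyphenyl)-2,5-dihydrofuran-3-carboxylate | COC(=O)C1=C(O[Si](C)(C)C(C)(C)C)CO[C@@H]1c1ccc(OC)c(OC)c1
F5 | step 5 | [(2R)-4-[(tert-butyldimethylsilyl)oxy]-2-(3,4-dimethoxyphenyl)-2,5-dihydrofuran-3-yl]methanol | OCC1=C(O[Si](C)(C)C(C)(C)C)CO[C@@H]1c1ccc(OC)c(OC)c1
F6 | step 5 | [(2S,3S,4S)-4-[(tert-butyldimethylsilyl)oxy]-2-(3,4-dimethoxyphenyl)oxolan-3-yl]methanol | OC[C@@H]1[C@H](O[Si](C)(C)C(C)(C)C)CO[C@@H]1c1ccc(OC)c(OC)c1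
F0 | step 7 | none | none
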